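Ring numbering: C1 (methylated epoxide carbon), C2 (ketone), C3 (ester carbon), C4 (side-chain carbon), C5 (CH2), C6 (epoxide CH). The carbocycle is cut at C4–C5 and C1–C2. C1 lies between oxygenated C2 and C6, and C4 is β to C2, so C5–C6–C1 maps onto a 3-oxopentanoate and C2–C3–C4 onto an enal. A one-pot aminocatalytic Michael addition (C4–C5, sets C4) and acid-driven aldol condensation with decarboxylation (C1–C2) join two acyclic achiral carbonyl compounds to a 5-alkynyl-2-methylcyclohexenone. Wharton transposition then moves the carbonyl to C2; acyloxylation, directed epoxidation, carbonylative coupling and a Schenck ene reaction finish.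

Key step: step 2

Assumption: the epoxide of step 3 is drawn as the expected major isomer (anti to the alkyne); the minor isomer is carried along, because the carbinol centre that derives from it becomes the ring carbonyl in step 5.

Step 1
Reactants: 1 3-(trimethylsilyl)prop-2-ynal; 2 2-(triphenyl-λ5-phosphanylidene)acetaldehyde
Product: 3 (2E)-5-(trimethylsilyl)pent-2-en-4-ynal
Conditions: CH2Cl2, 0 °C to rt
Reagents that add atoms: none
Why: Wittig olefination with the stabilised formyl ylide should give the (E)-enal, and the ynal is the more electrophilic aldehyde, so that a second homologation of the product stays minor.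

Step 2
Reactants: 3 (2E)-5-(trimethylsilyl)pent-2-en-4-ynal; 4 tert-butyl 3-oxopentanoate
Product: 7 (5S)-2-methyl-5-[(trimethylsilyl)ethynyl]cyclohex-2-en-1-one, via Michael adduct 5 (not isolated), via cyclised keto ester 6 (not isolated)
Conditions: (R)-2-{bis[3,5-bis(trifluoromethyl)phenyl][(trimethylsilyl)oxy]methyl}pyrrolidine (10 mol%), PhCO2H (10 mol%), toluene, rt; then TsOH·H2O (20 mol%), 80 °C, same flask
Reagents that add atoms: none
Why: Iminium activation of enal 3 by the (R)-diarylprolinol silyl ether lets the doubly activated CH2 of 4 add to the β-carbon (organocatalytic Michael addition, forming C4–C5 of the target), and after acid is added the ketone enolises towards its ethyl side and attacks the liberated aldehyde (intramolecular aldol, forming C1–C2), after which dehydration and loss of 2-methylpropene and CO2 should give 7. The closest known reaction type is the amine-catalysed Michael/aldol-condensation synthesis of 5-substituted cyclohex-2-enones from β-keto esters and enals, a [3+3] annulation of the Robinson type. The ring closes in a 6-(enolendo)-exo-trig aldol mode. The only stereocentre (C4 of the target) is set in the Michael step by the catalyst, whose bulky diaryl(silyloxy)methyl group shields one face of the s-trans (E)-iminium ion so that the nucleophile should enter from the open face. The step needs 1,4-addition in preference to 1,2- and 1,6-addition and closure through the γ-CH2 and not the α-carbon of the keto ester; the iminium ion and the silyl cap on the alkyne terminus secure the first, and the six-membered against a four-membered ring secures the second.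

Step 3
Reactants: 7 (5S)-2-methyl-5-[(trimethylsilyl)ethynyl]cyclohex-2-en-1-one
Product: 9 (1S,4S,6S)-4-ethynyl-1-methyl-7-oxabicyclo[4.1.0]heptan-2-one, via silylated epoxy ketone 8 (not isolated)
Conditions: 30% aq. H2O2, NaOH, MeOH, 0 °C to rt
Reagents that add atoms: hydrogen peroxide OO
Why: Weitz–Scheffer epoxidation, in which hydroperoxide anion adds to the enone β-carbon and the enolate closes the oxirane, mainly on the face opposite the C5 substituent, while methanolic hydroxide cleaves the alkynyl–silicon bond in the same flask; the two new centres are erased again in steps 4 and 5, so their control is not needed.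

Step 4
Reactants: 9 (1S,4S,6S)-4-ethynyl-1-methyl-7-oxabicyclo[4.1.0]heptan-2-one
Product: 11 (1S,5R)-5-ethynyl-2-methylcyclohex-2-en-1-ol, via epoxy hydrazone 10 (not isolated)
Conditions: N2H4·H2O, AcOH (cat.), MeOH, 0 °C to rt
Reagents that add atoms: none
Why: Wharton transposition, in which the hydrazone opens the epoxide to a vinyl diazene that loses N2, so that the former ketone carbon becomes the alkene CH (the later C6) and a carbinol stays on the former aldehyde carbon (the later C2) with the configuration of the epoxide.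

Step 5
Reactants: 11 (1S,5R)-5-ethynyl-2-methylcyclohex-2-en-1-ol
Product: 12 (5R)-5-ethynyl-2-methylcyclohex-2-en-1-one
Conditions: MnO2 (activated), CH2Cl2, rt
Reagents that add atoms: none
Why: Allylic oxidation with MnO2 gives the transposed enone, removes the carbinol centre so that both epimers converge, and places the ring carbonyl on C2 with free α′-hydrogens on C3.

Step 6
Reactants: 12 (5R)-5-ethynyl-2-methylcyclohex-2-en-1-one
Product: 13 (5R)-5-(1-iodoethenyl)-2-methylcyclohex-2-en-1-one
Conditions: NaI, Me3SiCl, H2O, MeCN, 0 °C to rt; Et3N on work-up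
Reagents that add atoms: sodium iodide [Na+].[I-] (converted in the flask into hydrogen iodide [H]I)
Why: Branched-selective hydroiodination, in which hydrogen iodide formed in the flask protonates the terminal alkyne carbon and iodide adds at the internal one, while iodide that adds to the enone is lost again on basic work-up; the 1-iodoethenyl group then serves as conformational anchor and as coupling handle.

Step 7
Reactants: 13 (5R)-5-(1-iodoethenyl)-2-methylcyclohex-2-en-1-one; 14 3-methylbutanoic acid
Product: 15 (1S,6R)-6-(1-iodoethenyl)-3-methyl-2-oxocyclohex-3-en-1-yl 3-methylbutanoate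
Conditions: Mn(OAc)3·2H2O, excess 14, benzene, reflux, water and AcOH removed azeotropically
Reagents that add atoms: none
Why: α′-Acyloxylation of the enone with manganese triacetate after ligand exchange with the acid, in which the manganese enolate of the C3 methylene receives the isovalerate on the face opposite the neighbouring 1-iodoethenyl group, which should give the trans ester, and the epimerisable centre can be equilibrated to this diequatorial isomer.

Step 8
Reactants: 15 (1S,6R)-6-(1-iodoethenyl)-3-methyl-2-oxocyclohex-3-en-1-yl 3-methylbutanoate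
Product: 16 (1S,2S,6R)-2-hydroxy-6-(1-iodoethenyl)-3-methylcyclohex-3-en-1-yl 3-methylbutanoate
Conditions: NaBH4, CeCl3·7H2O, MeOH, −78 °C
Reagents that add atoms: none
Why: Luche reduction gives 1,2-reduction only, and axial hydride delivery to the half-chair that holds ester and 1-iodoethenyl group equatorial should set the equatorial alcohol, trans to the ester and cis to the 1-iodoethenyl group.

Step 9
Reactants: 16 (1S,2S,6R)-2-hydroxy-6-(1-iodoethenyl)-3-methylcyclohex-3-en-1-yl 3-methylbutanoate
Product: 17 (1R,2R,3S,4R,6S)-2-hydroxy-4-(1-iodoethenyl)-1-methyl-7-oxabicyclo[4.1.0]heptan-3-yl 3-methylbutanoate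
Conditions: VO(acac)2 (cat.), t-BuOOH (in decane), CH2Cl2, 0 °C to rt
Reagents that add atoms: tert-butyl hydroperoxide CC(C)(C)OO
Why: Vanadium-catalysed hydroxyl-directed epoxidation delivers oxygen to the ring alkene from the face of the allylic alcohol, which sets both epoxide centres (C1 and C6) cis to the C4 substituent and trans to the ester, while the electron-poor, non-allylic vinyl iodide stays untouched.

Step 10
Reactants: 17 (1R,2R,3S,4R,6S)-2-hydroxy-4-(1-iodoethenyl)-1-methyl-7-oxabicyclo[4.1.0]heptan-3-yl 3-methylbutanoate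
Product: 18 (1S,3S,4R,6S)-4-(1-iodoethenyl)-1-methyl-2-oxo-7-oxabicyclo[4.1.0]heptan-3-yl 3-methylbutanoate
Conditions: Dess–Martin periodinane, pyridine, CH2Cl2, rt
Reagents that add atoms: none
Why: Dess–Martin oxidation under buffered conditions returns the C2 ketone without opening the epoxide or epimerising C3, and it removes the free hydroxyl that could otherwise trap the acylpalladium species of the next step as a lactone.

Step 11
Reactants: 18 (1S,3S,4R,6S)-4-(1-iodoethenyl)-1-methyl-2-oxo-7-oxabicyclo[4.1.0]heptan-3-yl 3-methylbutanoate; 19 tributyl(3-methylbut-2-en-1-yl)stannane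
Product: 20 (1S,3S,4S,6S)-1-methyl-4-(6-methyl-3-oxohepta-1,5-dien-2-yl)-2-oxo-7-oxabicyclo[4.1.0]heptan-3-yl 3-methylbutanoate
Conditions: CO (3 atm), Pd2(dba)3 (5 mol%), AsPh3 (20 mol%), THF, 45 °C
Reagents that add atoms: carbon monoxide [C-]#[O+]
Why: Carbonylative Stille coupling, in which oxidative addition of the vinyl iodide to zerovalent palladium, insertion of CO and transfer of the allyl group from tin through its unsubstituted CH2 terminus should give the β,γ-unsaturated ketone under neutral conditions that spare the epoxy ketone and the ester.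

Step 12
Reactants: 20 (1S,3S,4S,6S)-1-methyl-4-(6-methyl-3-oxohepta-1,5-dien-2-yl)-2-oxo-7-oxabicyclo[4.1.0]heptan-3-yl 3-methylbutanoate
Product: 21 (1S,3S,4S,6S)-4-[(4E)-6-hydroperoxy-6-methyl-3-oxohepta-1,4-dien-2-yl]-1-methyl-2-oxo-7-oxabicyclo[4.1.0]heptan-3-yl 3-methylbutanoate
Conditions: O2, 5,10,15,20-tetraphenylporphyrin (cat.), visible light, CH2Cl2, 0 °C
Reagents that add atoms: dioxygen O=O
Why: Schenck ene reaction, in which singlet oxygen attacks the trisubstituted alkene and abstracts an allylic hydrogen of the CH2 next to the carbonyl, which shifts the double bond into conjugation as the (E)-enone and places the hydroperoxide on the tertiary carbon, while the electron-poor α-methylene ketone does not react.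

Compound list
1 | 3-(trimethylsilyl)prop-2-ynal | C[Si](C)(C)C#CC=O | starting material
2 | 2-(triphenyl-λ5-phosphanylidene)acetaldehyde | O=CC=P(c1ccccc1)(c1ccccc1)c1ccccc1 | starting material
3 | (2E)-5-(trimethylsilyl)pent-2-en-4-ynal | C[Si](C)(C)C#C/C=C/C=O | intermediate
4 | tert-butyl 3-oxopentanoate | CCC(=O)CC(=O)OC(C)(C)C | starting material
5 | tert-butyl (3S)-3-(2-oxoethyl)-2-propanoyl-5-(trimethylsilyl)pent-4-ynoate (both C2 epimers) | C[Si](C)(C)C#C[C@@H](CC=O)C(C(=O)OC(C)(C)C)C(=O)CC | intermediate (not isolated)
6 | tert-butyl (6S)-3-methyl-2-oxo-6-[(trimethylsilyl)ethynyl]cyclohex-3-ene-1-carboxylate (both C1 epimers) | C[Si](C)(C)C#C[C@@H]1C(C(=O)OC(C)(C)C)C(=O)C(C)=CC1 | intermediate (not isolated)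
7 | (5S)-2-methyl-5-[(trimethylsilyl)ethynyl]cyclohex-2-en-1-one | C[Si](C)(C)C#C[C@@H]1CC(=O)C(C)=CC1 | intermediate
8 | (1S,4S,6S)-1-methyl-4-[(trimethylsilyl)ethynyl]-7-oxabicyclo[4.1.0]heptan-2-one | C[Si](C)(C)C#C[C@@H]1CC(=O)[C@@]2(C)O[C@H]2C1 | intermediate (not isolated)
9 | (1S,4S,6S)-4-ethynyl-1-methyl-7-oxabicyclo[4.1.0]heptan-2-one | C#C[C@@H]1CC(=O)[C@@]2(C)O[C@H]2C1 | intermediate
10 | hydrazone of epoxy ketone 9 (C=N–NH2 at the former carbonyl carbon, ring configuration as in 9) | C#C[C@@H]1CC(=NN)[C@@]2(C)O[C@H]2C1 | intermediate (not isolated)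
11 | (1S,5R)-5-ethynyl-2-methylcyclohex-2-en-1-ol | C#C[C@@H]1CC=C(C)[C@@H](O)C1 | intermediate
12 | (5R)-5-ethynyl-2-methylcyclohex-2-en-1-one | C#C[C@@H]1CC=C(C)C(=O)C1 | intermediate
13 | (5R)-5-(1-iodoethenyl)-2-methylcyclohex-2-en-1-one | IC(=C)[C@@H]1CC=C(C)C(=O)C1 | intermediate
14 | 3-methylbutanoic acid | CC(C)CC(=O)O | starting material
15 | (1S,6R)-6-(1-iodoethenyl)-3-methyl-2-oxocyclohex-3-en-1-yl 3-methylbutanoate | IC(=C)[C@@H]1CC=C(C)C(=O)[C@H]1OC(=O)CC(C)C | intermediate
16 | (1S,2S,6R)-2-hydroxy-6-(1-iodoethenyl)-3-methylcyclohex-3-en-1-yl 3-methylbutanoate | IC(=C)[C@@H]1CC=C(C)[C@H](O)[C@H]1OC(=O)CC(C)C | intermediate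
17 | (1R,2R,3S,4R,6S)-2-hydroxy-4-(1-iodoethenyl)-1-methyl-7-oxabicyclo[4.1.0]heptan-3-yl 3-methylbutanoate | IC(=C)[C@@H]1C[C@@H]2O[C@]2(C)[C@H](O)[C@H]1OC(=O)CC(C)C | intermediate
18 | (1S,3S,4R,6S)-4-(1-iodoethenyl)-1-methyl-2-oxo-7-oxabicyclo[4.1.0]heptan-3-yl 3-methylbutanoate | IC(=C)[C@@H]1C[C@@H]2O[C@]2(C)C(=O)[C@H]1OC(=O)CC(C)C | intermediate
19 | tributyl(3-methylbut-2-en-1-yl)stannane | CCCC[Sn](CCCC)(CCCC)CC=C(C)C | starting material
20 | (1S,3S,4S,6S)-1-methyl-4-(6-methyl-3-oxohepta-1,5-dien-2-yl)-2-oxo-7-oxabicyclo[4.1.0]heptan-3-yl 3-methylbutanoate | C=C(C(=O)CC=C(C)C)[C@@H]1C[C@@H]2O[C@]2(C)C(=O)[C@H]1OC(=O)CC(C)C | intermediate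
21 | (1S,3S,4S,6S)-4-[(4E)-6-hydroperoxy-6-methyl-3-oxohepta-1,4-dien-2-yl]-1-methyl-2-oxo-7-oxabicyclo[4.1.0]heptan-3-yl 3-methylbutanoate | C=C(C(=O)/C=C/C(C)(C)OO)[C@@H]1C[C@@H]2O[C@]2(C)C(=O)[C@H]1OC(=O)CC(C)C | target

Total step count: 12 steps. Longest linear sequence: 12 steps (1 to 21).

Steps most likely to fail

1. Step 6. What may go wrong: conjugate addition of iodide to the enone that is not reversed on work-up, a second addition of hydrogen iodide to the alkyne, or loss of regiocontrol. Fallback: the route leaves at 12. Ruthenium-catalysed hydrosilylation ([Cp*Ru(MeCN)3]PF6, Et3SiH, CH2Cl2, 0 °C), which places silicon on the internal alkyne carbon, should give (5R)-2-methyl-5-[1-(triethylsilyl)ethenyl]cyclohex-2-en-1-one F1. Iododesilylation of this vinylsilane with N-iodosuccinimide in 1,1,1,3,3,3-hexafluoropropan-2-ol at 0 °C comes back to the route at 13.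

2. Step 7. What may go wrong: transfer of acetate in place of isovalerate, incomplete oxidation, or poor facial selectivity at C3. Fallback: the route leaves at 13. Kinetic deprotonation at the α′-methylene (LiN(SiMe3)2, THF, −78 °C) and trapping with Me3SiCl should give the silyl dienol ether {[(3R)-3-(1-iodoethenyl)-6-methylcyclohexa-1,5-dien-1-yl]oxy}trimethylsilane F2. Rubottom oxidation (3-chloroperbenzoic acid, NaHCO3, CH2Cl2, −20 °C, then dilute acid) should attack anti to the 1-iodoethenyl group and give (5R,6S)-6-hydroxy-5-(1-iodoethenyl)-2-methylcyclohex-2-en-1-one F3. Esterification with 3-methylbutanoyl chloride (pyridine, 4-(dimethylamino)pyridine, CH2Cl2) comes back to the route at 15.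

3. Step 11. What may go wrong: transfer of the prenyl group without insertion of CO or through its substituted terminus, or palladium-induced isomerisation of the epoxy ketone or of the β,γ-unsaturated ketone. Fallback: the route leaves at 17, before step 10. Dess–Martin oxidation of commercial 4-methylpent-3-en-1-ol gives 4-methylpent-3-enal F4, which is used at once in a Nozaki–Hiyama–Kishi coupling with 17 (CrCl2, NiCl2 (cat.), DMSO, rt). This aldehyde-selective addition should give (1R,2R,3S,4S,6S)-2-hydroxy-4-(3-hydroxy-6-methylhepta-1,5-dien-2-yl)-1-methyl-7-oxabicyclo[4.1.0]heptan-3-yl 3-methylbutanoate F5 as a mixture of side-chain carbinol epimers. Dess–Martin oxidation of both secondary alcohols comes back to the route at 20, so that steps 10 and 11 are bypassed.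

Further compounds
F1 | step 6 | (5R)-2-methyl-5-[1-(triethylsilyl)ethenyl]cyclohex-2-en-1-one | C=C([Si](CC)(CC)CC)[C@@H]1CC=C(C)C(=O)C1
F2 | step 7 | {[(3R)-3-(1-iodoethenyl)-6-methylcyclohexa-1,5-dien-1-yl]oxy}trimethylsilane | IC(=C)[C@@H]1CC=C(C)C(O[Si](C)(C)C)=C1
F3 | step 7 | (5R,6S)-6-hydroxy-5-(1-iodoethenyl)-2-methylcyclohex-2-en-1-one | IC(=C)[C@@H]1CC=C(C)C(=O)[C@H]1O
F4 | step 11 | 4-methylpent-3-enal | CC(C)=CCC=O
F5 | step 11 | (1R,2R,3S,4S,6S)-2-hydroxy-4-(3-hydroxy-6-methylhepta-1,5-dien-2-yl)-1-methyl-7-oxabicyclo[4.1.0]heptan-3-yl 3-methylbutanoate (both side-chain carbinol epimers) | C=C(C(O)CC=C(C)C)[C@@H]1C[C@@H]2O[C@]2(C)[C@H](O)[C@H]1OC(=O)CC(C)C
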